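**Retrosynthetic overview**

1. Feature: in the butan-2-one chain of tsangin C (C2 ketone, C3 methyl-bearing stereocentre, C4 stereocentre carrying ring B and the ester oxygen), the ketone carbon C2 and the ester carbonyl carbon bearing ring A are linked through C3–C4–O. Drawn as one C=C bond instead of two C=O groups, they close a five-membered enol ether, ring C, so the target is the oxidatively opened form of a trans-2,5-diaryl-3,4-dimethyl-2,3-dihydrofuran.
2. Last disconnection: ozonolysis of the enol-ether C=C of dihydrofuran 8 gives the benzoate and the methyl ketone at once; the trans ring stereocentres become (3S,4R) of the chain.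
3. Key disconnection: ring C from diazo ketone 6 and (E)-isoelemicin 4 by a formal (3+2) annulation. Asymmetric cyclopropanation makes the C2–C3 bond and sets C3; Cloke–Wilson ring expansion makes the O–C4 bond and sets C4 trans to it.
4. Both partners come from 3,4,5-trimethoxybenzaldehyde 1 through one carbinol 2 (oxidation and diazo transfer to 6; dehydration to 4). Rings A and B are bought; ring C is the only ring formed and is opened again in the last step.

Key step: step 6

The enantiomer of Rh2(PTTL)4 (Rh2[N-phthaloyl-tert-leucinate]4) is chosen so that the alkene face selected for this carbene–alkene pair is the one leading to (2R,3R)-8.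

Numbering: chain atoms of the target follow butan-2-one; ring C atoms follow furan (O1, C2 aryl-bearing sp3 carbon, C3 methyl-bearing sp3 carbon, C4=C5).

**Route**

Step 1
Reactants: 1 3,4,5-trimethoxybenzaldehyde
Product: 2 (±)-1-(3,4,5-trimethoxyphenyl)propan-1-ol
Conditions: EtMgBr (1.2 equiv), THF, 0 → 23 °C; aqueous work-up
Reagents that add atoms: ethylmagnesium bromide, CC[Mg]Br
Why: Grignard 1,2-addition to a non-enolisable aryl aldehyde; the carbinol centre is racemic and is removed in both later branches.

Step 2
Reactants: 2 (±)-1-(3,4,5-trimethoxyphenyl)propan-1-ol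
Product: 3 1-(3,4,5-trimethoxyphenyl)propan-1-one
Conditions: MnO2 (activated, 10 equiv), CH2Cl2, 23 °C
Reagents that add atoms: none
Why: Heterogeneous MnO2 oxidation is selective for benzylic alcohols and should leave the trimethoxyarene untouched.

Step 3
Reactants: 2 (±)-1-(3,4,5-trimethoxyphenyl)propan-1-ol
Product: 4 (E)-isoelemicin, (E)-1,2,3-trimethoxy-5-(prop-1-en-1-yl)benzene
Conditions: TsOH·H2O (2 mol %), toluene (0.05 M), reflux, Dean–Stark; AgNO3-impregnated silica if any Z isomer has to be removed
Reagents that add atoms: none
Why: Acid-catalysed E1 dehydration through the ring-stabilised benzylic cation should give the conjugated alkene, with the E isomer favoured thermodynamically under the reversible conditions and dilution limiting cationic dimerisation.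

Step 4
Reactants: 3 1-(3,4,5-trimethoxyphenyl)propan-1-one
Product: 5 (±)-4,4,4-trifluoro-2-methyl-1-(3,4,5-trimethoxyphenyl)butane-1,3-dione (used crude)
Conditions: LiN(SiMe3)2 (1.1 equiv), THF, −78 °C; CF3CO2CH2CF3 (1.2 equiv), −78 °C; 5% aq. HCl
Reagents that add atoms: 2,2,2-trifluoroethyl trifluoroacetate, O=C(OCC(F)(F)F)C(F)(F)F
Why: The ketone has one enolisable side, so its lithium enolate undergoes Claisen-type C-acylation with the activated trifluoroacetate, giving the activated substrate for deacylative diazo transfer.

Step 5
Reactants: 5 (±)-4,4,4-trifluoro-2-methyl-1-(3,4,5-trimethoxyphenyl)butane-1,3-dione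
Product: 6 2-diazo-1-(3,4,5-trimethoxyphenyl)propan-1-one
Conditions: MsN3 (1.5 equiv), Et3N (1.5 equiv), H2O (1 equiv), MeCN, 23 °C; filtration through Et3N-deactivated silica, stored cold
Reagents that add atoms: methanesulfonyl azide, CS(=O)(=O)N=[N+]=[N-]
Why: Regitz-type deacylative diazo transfer, in which the enolate of 5 attacks the sulfonyl azide and the adduct fragments with loss of the trifluoroacetyl group, so a carbon with a single α-hydrogen can be diazotised.

Step 6
Reactants: 6 2-diazo-1-(3,4,5-trimethoxyphenyl)propan-1-one; 4 (E)-isoelemicin (1.5 equiv)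
Product: 8 (2R,3R)-3,4-dimethyl-2,5-bis(3,4,5-trimethoxyphenyl)-2,3-dihydrofuran (trans), via cyclopropyl ketone 7 (not isolated)
Conditions: Rh2(PTTL)4 (1 mol %, whichever hand gives the (2R,3R) product), CH2Cl2/toluene, −78 °C, 6 added over 3 h; then Sc(OTf)3 (10 mol %), 4 Å MS, −78 → 23 °C; Et3N quench, Et3N-deactivated silica
Reagents that add atoms: none
Why: Proposed new method: Rh2(PTTL)4 takes N2 from 6 and the divalent-rhodium acyl(methyl)carbenoid adds across the alkene of 4 in a concerted, asynchronous [2+1] closure with retention of the E geometry, giving cyclopropyl ketone 7 and with it the bond between the acyl-bearing carbon and the methyl-bearing carbon; the closest known reaction type is the low-temperature enantioselective cyclopropanation of styrenes by α-alkyl-α-diazo carbonyl compounds under this bulky carboxylate, where the ligand wall and −78 °C hold back the 1,2-hydride shift, helped here because the migrating hydrogen would have to come from a methyl group. Sc(OTf)3 then binds the aroyl oxygen and ionises the bond between the quaternary acyl carbon and the benzylic carbon, the only ring bond flanked by a donor (ring B) and an acceptor, to a scandium enolate and a benzylic cation, as in Lewis-acid Cloke–Wilson rearrangements of 2-aryl cyclopropyl ketones. Ring C is closed by the enolate oxygen attacking the cation, a stepwise polar cation–enolate recombination that forms the O–C2 bond of the five-membered ring. C3 is set by the catalyst's choice of alkene face in the cyclopropanation and is not touched afterwards, whereas C2 is set in the ring closure trans to the C3 methyl, kinetically because the aryl group turns away from the methyl and thermodynamically because the benzylic C–O bond re-ionises under the Lewis acid. The step needs carbene transfer to outrun the hydride shift (excess electron-rich alkene, slow addition of 6), the same alkene face in both cyclopropane diastereomers (the two other cyclopropane centres are erased), and O- rather than C-closure of the cation (a catalytic, mild Lewis acid, low temperature and the amine quench are meant to keep Friedel–Crafts attack on ring A and proton loss next to the cation in check).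

Step 7
Reactants: 8 (2R,3R)-3,4-dimethyl-2,5-bis(3,4,5-trimethoxyphenyl)-2,3-dihydrofuran
Product: 10 tsangin C [(1R,2S)-2-methyl-3-oxo-1-(3,4,5-trimethoxyphenyl)butyl 3,4,5-trimethoxybenzoate], via methoxy hydroperoxide 9 (not isolated)
Conditions: O3, CH2Cl2/MeOH (5:1), −78 °C, Sudan Red 7B end point; Me2S, −78 → 23 °C
Reagents that add atoms: ozone, [O-][O+]=O
Why: Criegee ozonolysis with reductive work-up, in which ozone should add to the electron-rich enol ether far faster than to the arenes, the primary ozonide fragments to the aryl ester and a ketone oxide that methanol traps as 9, and Me2S reduces 9 to the methyl ketone under neutral conditions that leave both stereocentres untouched.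

**Compound list**

1 | 3,4,5-trimethoxybenzaldehyde | COc1cc(C=O)cc(OC)c1OC | starting material
2 | (±)-1-(3,4,5-trimethoxyphenyl)propan-1-ol | CCC(O)c1cc(OC)c(OC)c(OC)c1 | intermediate
3 | 1-(3,4,5-trimethoxyphenyl)propan-1-one | CCC(=O)c1cc(OC)c(OC)c(OC)c1 | intermediate
4 | (E)-isoelemicin, (E)-1,2,3-trimethoxy-5-(prop-1-en-1-yl)benzene | COc1cc(/C=C/C)cc(OC)c1OC | intermediate
5 | (±)-4,4,4-trifluoro-2-methyl-1-(3,4,5-trimethoxyphenyl)butane-1,3-dione (keto form drawn; C2 not defined) | CC(C(=O)C(F)(F)F)C(=O)c1cc(OC)c(OC)c(OC)c1 | intermediate
6 | 2-diazo-1-(3,4,5-trimethoxyphenyl)propan-1-one | CC(=[N+]=[N-])C(=O)c1cc(OC)c(OC)c(OC)c1 | intermediate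
7 | [(1S,2S,3R)-1,2-dimethyl-3-(3,4,5-trimethoxyphenyl)cyclopropyl](3,4,5-trimethoxyphenyl)methanone (drawn as the diastereomer with the aroyl group trans to ring B; the C1 epimer would give the same 8) | C[C@]1(C(=O)c2cc(OC)c(OC)c(OC)c2)[C@@H](C)[C@@H]1c1cc(OC)c(OC)c(OC)c1 | intermediate (not isolated)
8 | (2R,3R)-3,4-dimethyl-2,5-bis(3,4,5-trimethoxyphenyl)-2,3-dihydrofuran (trans) | CC1=C(c2cc(OC)c(OC)c(OC)c2)O[C@@H](c2cc(OC)c(OC)c(OC)c2)[C@@H]1C | intermediate
9 | (1R,2S)-3-hydroperoxy-3-methoxy-2-methyl-1-(3,4,5-trimethoxyphenyl)butyl 3,4,5-trimethoxybenzoate (both C3 epimers; that centre becomes the ketone) | COc1cc(C(=O)O[C@@H](c2cc(OC)c(OC)c(OC)c2)[C@H](C)C(C)(OC)OO)cc(OC)c1OC | intermediate (not isolated)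
10 | tsangin C, (1R,2S)-2-methyl-3-oxo-1-(3,4,5-trimethoxyphenyl)butyl 3,4,5-trimethoxybenzoate | COc1cc(C(=O)O[C@@H](c2cc(OC)c(OC)c(OC)c2)[C@H](C)C(C)=O)cc(OC)c1OC | target

**Step count**

Total steps: 7. Longest linear sequence: 6 steps (steps 1, 2, 4, 5, 6, 7 from aldehyde 1); step 3 is the one-step branch to alkene 4.

**Steps most likely to fail**

1. Step 6 (proposed new method).
   - Carbene transfer to the 1,2-disubstituted alkene may be too slow at −78 °C, so that 1,2-hydride shift or carbene dimerisation takes over.
   - Alkene-face selection may be weak or differ between the two cyclopropane diastereomers, lowering the enantiomeric purity at C3.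
   - In the ring expansion, the benzylic cation may close onto ring A (Friedel–Crafts, six-membered ketone) or lose a proton, which would also scramble C3.
   - Fallback by known chemistry, setting out from aldehyde 1 and rejoining the route at target 10: Brown crotylboration of 1 with the (E)-crotylborane made from trans-2-butene, n-BuLi, KOtBu, (+)-Ipc2BOMe and BF3·OEt2 (THF, −78 °C; NaOH, H2O2 work-up) should deliver the crotyl group to the Re face of the aryl aldehyde through a chair transition state and give the anti homoallylic alcohol (1R,2R)-2-methyl-1-(3,4,5-trimethoxyphenyl)but-3-en-1-ol F1. Acylation with 3,4,5-trimethoxybenzoyl chloride (pyridine, cat. DMAP, CH2Cl2, 0 → 23 °C) gives the ester (1R,2R)-2-methyl-1-(3,4,5-trimethoxyphenyl)but-3-en-1-yl 3,4,5-trimethoxybenzoate F2. Tsuji–Wacker oxidation of the terminal alkene (PdCl2 10 mol %, CuCl, O2, DMF/H2O, 23 °C) then gives the methyl ketone 10.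

2. Step 7.
   - Ozone may attack the electron-rich trimethoxyphenyl rings alongside the enol ether, or peroxidic intermediates may be reduced incompletely.
   - Fallback setting out from 8 and rejoining at 10: dihydroxylation of the enol-ether double bond (OsO4 5 mol %, NMO, acetone/H2O, 0 °C) gives the cyclic hemiketal diol (4S,5R)-3,4-dimethyl-2,5-bis(3,4,5-trimethoxyphenyl)oxolane-2,3-diol F3. Criegee glycol cleavage with Pb(OAc)4 (CH2Cl2, 0 °C) breaks the C2–C3 bond of F3 and gives the ester and the methyl ketone of 10 directly.

3. Step 5.
   - Diazo transfer with loss of the trifluoroacetyl group may be incomplete at the substituted carbon, or the α-methyl diazo ketone may lose nitrogen under traces of acid during isolation.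
   - Fallback setting out from 3 and rejoining at 6: Riley oxidation of 3 (SeO2, dioxane/H2O, reflux) gives 1-(3,4,5-trimethoxyphenyl)propane-1,2-dione F4. Condensation with TsNHNH2 (MeOH, 23 °C) at the more electrophilic acetyl carbonyl gives the mono-tosylhydrazone 1-(3,4,5-trimethoxyphenyl)propane-1,2-dione 2-(p-toluenesulfonylhydrazone) F5. Base (Et3N, CH2Cl2, 23 °C) eliminates p-toluenesulfinate in a Bamford–Stevens-type step to give 6 in solution, which can be dried and used without chromatography.

**Further compounds**

F1 | step 6 | (1R,2R)-2-methyl-1-(3,4,5-trimethoxyphenyl)but-3-en-1-ol | O[C@@H](c1cc(OC)c(OC)c(OC)c1)[C@H](C)C=C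
F2 | step 6 | (1R,2R)-2-methyl-1-(3,4,5-trimethoxyphenyl)but-3-en-1-yl 3,4,5-trimethoxybenzoate | COc1cc(C(=O)O[C@@H](c2cc(OC)c(OC)c(OC)c2)[C@H](C)C=C)cc(OC)c1OC
F3 | step 7 | (4S,5R)-3,4-dimethyl-2,5-bis(3,4,5-trimethoxyphenyl)oxolane-2,3-diol (cis-diol; C2 and C3 not assigned, both become carbonyl carbons) | CC1(O)C(O)(c2cc(OC)c(OC)c(OC)c2)O[C@@H](c2cc(OC)c(OC)c(OC)c2)[C@@H]1C
F4 | step 5 | 1-(3,4,5-trimethoxyphenyl)propane-1,2-dione | CC(=O)C(=O)c1cc(OC)c(OC)c(OC)c1
F5 | step 5 | 1-(3,4,5-trimethoxyphenyl)propane-1,2-dione 2-(p-toluenesulfonylhydrazone) (C=N geometry not assigned) | CC(=NNS(=O)(=O)c1ccc(C)cc1)C(=O)c1cc(OC)c(OC)c(OC)c1
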